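**Retrosynthetic overview**
1. The last bond made is C2(propanoate)–C2(octenoate): a nickel-hydride radical hydroalkylation joins a silyl oct-2-ynoate to the racemic α-bromopropanoate of the benzofuranylmethanol. It sets the (R)-centre and the (Z)-alkene together; the silyl ester is cleaved in the work-up.
2. The α-bromo ester comes from the (S)-benzofuranylmethanol and 2-bromopropanoic acid; the ynoate comes from hept-1-yne, CO2 and TIPSCl.
3. The hydroxymethyl carbon is attached by bromine–lithium exchange and formaldehyde on (S)-5-bromo-2-isopropenyl-2,3-dihydrobenzofuran.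
4. Ring formation: only the dihydrofuran ring (ring B) is built, on the benzene ring (ring A) of 4-bromophenol, by ortho-iodination and an asymmetric palladium heteroannulation with isoprene (second step of the route).

Assumption: the ligand antipodes named in steps 2 and 6 are taken to give the (S)- and (R)-centres respectively; if a pilot run shows the opposite sense, the mirror-image ligand is used and nothing else changes.

**Step 1**
Reactants: 1 4-bromophenol
Product: 2 4-bromo-2-iodophenol
Conditions: NIS (1.05 equiv), TsOH·H2O (10 mol%), MeCN, 0 °C to rt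
Reagents that add atoms: N-iodosuccinimide, O=C1CCC(=O)N1I
Why: Electrophilic aromatic iodination; the para position is blocked by bromine, so acid-activated NIS iodinates ortho to OH, and one equivalent keeps it at mono-iodination.

**Step 2**
Reactants: 2 4-bromo-2-iodophenol; 3 isoprene (2-methylbuta-1,3-diene)
Product: 4 (2S)-5-bromo-2-(prop-1-en-2-yl)-2,3-dihydro-1-benzofuran
Conditions: isoprene (3 equiv), Pd2(dba)3·CHCl3 (2.5 mol%), (S,Rs)-tert-butanesulfinamide monophosphine ligand of the TY-Phos type (10 mol%), PhONa (2 equiv), CH2Cl2, 40 °C, sealed tube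
Reagents that add atoms: none
Why: Larock-type heteroannulation run as an asymmetric Heck/Tsuji–Trost cascade: zerovalent palladium inserts into C–I far faster than into C–Br, the aryl group adds to the unsubstituted vinyl terminus of isoprene, and the phenoxide closes ring B on the internal carbon of the π-allylpalladium intermediate, the chiral ligand fixing C2 as (S).

**Step 3**
Reactants: 4 (2S)-5-bromo-2-(prop-1-en-2-yl)-2,3-dihydro-1-benzofuran; 5 formaldehyde (used as dry paraformaldehyde)
Product: 8 [(2S)-2-(prop-1-en-2-yl)-2,3-dihydro-1-benzofuran-5-yl]methanol, via aryllithium 6 (not isolated), via lithium alkoxide 7 (not isolated)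
Conditions: n-BuLi (1.1 equiv), THF, −78 °C, 20 min; (CH2O)n (3 equiv), −78 °C to rt; H2O
Reagents that add atoms: none
Why: Bromine–lithium exchange followed by 1,2-addition of the aryllithium to formaldehyde (hydroxymethylation); at −78 °C exchange outruns deprotonation and C2 is untouched.

**Step 4**
Reactants: 8 [(2S)-2-(prop-1-en-2-yl)-2,3-dihydro-1-benzofuran-5-yl]methanol; 9 2-bromopropanoic acid (racemic)
Product: 10 [(2S)-2-(prop-1-en-2-yl)-2,3-dihydro-1-benzofuran-5-yl]methyl (2RS)-2-bromopropanoate (about 1:1 epimers at the bromine-bearing carbon)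
Conditions: 9 (1.2 equiv), DIC (1.2 equiv), DMAP (5 mol%), CH2Cl2, 0 °C to rt
Reagents that add atoms: none
Why: Steglich esterification under neutral conditions that spare the acid-sensitive para-alkoxybenzyl alcohol and the allylic aryl ether; the bromine-bearing carbon is left unselective on purpose because step 6 erases it.

**Step 5**
Reactants: 11 hept-1-yne; 12 carbon dioxide
Product: 15 triisopropylsilyl oct-2-ynoate, via lithium heptynide 13 (not isolated), via lithium oct-2-ynoate 14 (not isolated)
Conditions: n-BuLi (1.0 equiv), THF, −78 °C; CO2 (gas), −78 to 0 °C; N2 purge; TIPSCl (1.05 equiv), DMAP (5 mol%), 0 °C to rt; filtration, short-path distillation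
Reagents that add atoms: triisopropylsilyl chloride (TIPSCl), CC(C)[Si](Cl)(C(C)C)C(C)C
Why: Acetylide carboxylation followed by O-silylation of the lithium carboxylate in the same flask; the bulky silyl ester masks the acid through step 6 and is removed by fluoride.

**Step 6**
Reactants: 10 [(2S)-2-(prop-1-en-2-yl)-2,3-dihydro-1-benzofuran-5-yl]methyl (2RS)-2-bromopropanoate; 15 triisopropylsilyl oct-2-ynoate
Product: 17 (2Z)-2-[(2R)-1-oxo-1-{[(2S)-2-(prop-1-en-2-yl)-2,3-dihydro-1-benzofuran-5-yl]methoxy}propan-2-yl]oct-2-enoic acid, via silyl ester 16 (not isolated)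
Conditions: 10 (1.0 equiv), 15 (1.5 equiv), NiBr2·glyme (10 mol%), (4S,4′S)-2,2′-(propane-2,2-diyl)bis(4-phenyl-4,5-dihydro-1,3-oxazole) (12 mol%), (EtO)2MeSiH (2.0 equiv), anhydrous K3PO4 (2.0 equiv), DMA/THF, 0 °C; then HF·pyridine, pyridine, THF, 0 °C
Reagents that add atoms: none
Why: Proposed new method: the ligated nickel hydride (from NiBr2·glyme, silane and phosphate) adds syn across the polarised ynoate with hydride at C3 and nickel at the ester-bearing C2, monovalent nickel abstracts bromine from either epimer of 10 to give one planar α-ester radical, and capture of that radical by the (E)-alkenylnickel followed by C–C reductive elimination from trivalent nickel in the chiral pocket sets C2 of the propanoate as (R) (enantioconvergent) with retention of alkene geometry, so the new C–C bond is cis to the vinyl hydrogen ((Z)-acid), after which fluoride cleaves the silyl ester; the closest known reaction types are the nickel-hydride enantioconvergent reductive hydroalkylation of alkenes and alkynes with racemic α-halo carbonyl compounds and the syn-hydrometalation of ynoates at the α-carbon.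

**Compound list**
1 | 4-bromophenol | Oc1ccc(Br)cc1 | starting material
2 | 4-bromo-2-iodophenol | Oc1ccc(Br)cc1I | intermediate
3 | isoprene (2-methylbuta-1,3-diene) | C=CC(C)=C | starting material
4 | (2S)-5-bromo-2-(prop-1-en-2-yl)-2,3-dihydro-1-benzofuran | C=C(C)[C@@H]1Cc2cc(Br)ccc2O1 | intermediate
5 | formaldehyde (as paraformaldehyde) | C=O | starting material
6 | [(2S)-2-(prop-1-en-2-yl)-2,3-dihydro-1-benzofuran-5-yl]lithium | C=C(C)[C@@H]1Cc2cc([Li])ccc2O1 | intermediate
7 | lithium [(2S)-2-(prop-1-en-2-yl)-2,3-dihydro-1-benzofuran-5-yl]methanolate | C=C(C)[C@@H]1Cc2cc(C[O-])ccc2O1.[Li+] | intermediate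
8 | [(2S)-2-(prop-1-en-2-yl)-2,3-dihydro-1-benzofuran-5-yl]methanol | C=C(C)[C@@H]1Cc2cc(CO)ccc2O1 | intermediate
9 | 2-bromopropanoic acid (racemic) | CC(Br)C(=O)O | starting material
10 | [(2S)-2-(prop-1-en-2-yl)-2,3-dihydro-1-benzofuran-5-yl]methyl (2RS)-2-bromopropanoate | C=C(C)[C@@H]1Cc2cc(COC(=O)C(C)Br)ccc2O1 | intermediate
11 | hept-1-yne | CCCCCC#C | starting material
12 | carbon dioxide | O=C=O | starting material
13 | lithium hept-1-yn-1-ide | CCCCCC#C[Li] | intermediate
14 | lithium oct-2-ynoate | CCCCCC#CC(=O)[O-].[Li+] | intermediate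
15 | triisopropylsilyl oct-2-ynoate | CCCCCC#CC(=O)O[Si](C(C)C)(C(C)C)C(C)C | intermediate
16 | triisopropylsilyl (2Z)-2-[(2R)-1-oxo-1-{[(2S)-2-(prop-1-en-2-yl)-2,3-dihydro-1-benzofuran-5-yl]methoxy}propan-2-yl]oct-2-enoate | C=C(C)[C@@H]1Cc2cc(COC(=O)[C@H](C)/C(=C/CCCCC)C(=O)O[Si](C(C)C)(C(C)C)C(C)C)ccc2O1 | intermediate
17 | (2Z)-2-[(2R)-1-oxo-1-{[(2S)-2-(prop-1-en-2-yl)-2,3-dihydro-1-benzofuran-5-yl]methoxy}propan-2-yl]oct-2-enoic acid | C=C(C)[C@@H]1Cc2cc(COC(=O)[C@H](C)/C(=C/CCCCC)C(=O)O)ccc2O1 | target

**Totals**
Total steps: 6. Longest linear sequence: 5 (steps 1, 2, 3, 4, 6); step 5 is a one-step side branch.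

**Steps most likely to fail, with fallbacks**

Step 6 (highest risk). The hydride may add with the wrong regiochemistry, or the α-nickel enoate may lose its geometry through an allenoate form. A plain benzylic ester may give modest enantiocontrol. The isopropenyl group can react with nickel hydride or with the α-ester radical, the product enoate can be over-reduced, and phosphate may epimerise the new centre. The fallback sets out from 15 and comes back at 16. Syn-hydrostannation of 15 (Bu3SnH, Pd(PPh3)4 2 mol%, THF, 0 °C) puts tin on the ester-bearing carbon and gives triisopropylsilyl (2E)-2-(tributylstannyl)oct-2-enoate F1. Iododestannylation with retention (I2, CH2Cl2, 0 °C) gives triisopropylsilyl (2E)-2-iodooct-2-enoate F2. A nickel-catalysed enantioconvergent reductive cross-electrophile coupling of F2 with 10 (NiCl2·glyme, the same bis(oxazoline) ligand, Mn powder, NaI, DMA, 0 °C) then gives 16, which is desilylated as in step 6. The bond is still made by capture of the α-ester radical at nickel, but the alkene geometry is fixed beforehand in a stereodefined alkenyl iodide and no metal hydride is present.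

Step 2. The catalyst may also engage the C–Br bond, the enantiomeric excess on an iodide substrate may be lower than hoped, or isoprene may insert with the other regiochemistry. The fallback sets out from 1 and comes back at 4. The sodium phenoxide of 1 (NaH, toluene, rt) is C-alkylated at the ortho position with 1-bromo-3-methylbut-2-ene to give 4-bromo-2-(3-methylbut-2-en-1-yl)phenol F3. Acetylation (Ac2O, pyridine) gives 4-bromo-2-(3-methylbut-2-en-1-yl)phenyl acetate F4. Shi epoxidation (D-fructose-derived ketone 1,2:4,5-di-O-isopropylidene-β-D-erythro-2,3-hexodiulo-2,6-pyranose 30 mol%, 2KHSO5·KHSO4·K2SO4, K2CO3, MeCN/dimethoxymethane/aqueous buffer pH 10.5, 0 °C) gives 4-bromo-2-{[(2R)-3,3-dimethyloxiran-2-yl]methyl}phenyl acetate F5. K2CO3 in MeOH removes the acetate, and the phenoxide opens the epoxide 5-exo with inversion to give 2-[(2S)-5-bromo-2,3-dihydro-1-benzofuran-2-yl]propan-2-ol F6. Dehydration toward a methyl group with Burgess reagent (methyl N-(triethylammoniosulfonyl)carbamate, PhMe, 60 °C) gives 4.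

Step 5. The triisopropylsilyl ester may hydrolyse on isolation or be cleaved too early by the phosphate in step 6. The fallback sets out from 14 and comes back at 17. Acidification of 14 (aqueous HCl) gives oct-2-ynoic acid F7. Steglich esterification with 2-(trimethylsilyl)ethanol (DIC, DMAP, CH2Cl2) gives 2-(trimethylsilyl)ethyl oct-2-ynoate F8. The step 6 coupling with 10, without the fluoride work-up, gives 2-(trimethylsilyl)ethyl (2Z)-2-[(2R)-1-oxo-1-{[(2S)-2-(prop-1-en-2-yl)-2,3-dihydro-1-benzofuran-5-yl]methoxy}propan-2-yl]oct-2-enoate F9, which is isolated. A separate fluoride deprotection (tris(dimethylamino)sulfonium difluorotrimethylsilicate, DMF, 0 °C) gives 17.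

**Further compounds**
F1 | step 6 | triisopropylsilyl (2E)-2-(tributylstannyl)oct-2-enoate | CCCCC/C=C(/[Sn](CCCC)(CCCC)CCCC)C(=O)O[Si](C(C)C)(C(C)C)C(C)C
F2 | step 6 | triisopropylsilyl (2E)-2-iodooct-2-enoate | CCCCC/C=C(/I)C(=O)O[Si](C(C)C)(C(C)C)C(C)C
F3 | step 2 | 4-bromo-2-(3-methylbut-2-en-1-yl)phenol | CC(C)=CCc1cc(Br)ccc1O
F4 | step 2 | 4-bromo-2-(3-methylbut-2-en-1-yl)phenyl acetate | CC(C)=CCc1cc(Br)ccc1OC(C)=O
F5 | step 2 | 4-bromo-2-{[(2R)-3,3-dimethyloxiran-2-yl]methyl}phenyl acetate | CC1(C)O[C@@H]1Cc1cc(Br)ccc1OC(C)=O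
F6 | step 2 | 2-[(2S)-5-bromo-2,3-dihydro-1-benzofuran-2-yl]propan-2-ol | CC(C)(O)[C@@H]1Cc2cc(Br)ccc2O1
F7 | step 5 | oct-2-ynoic acid | CCCCCC#CC(=O)O
F8 | step 5 | 2-(trimethylsilyl)ethyl oct-2-ynoate | CCCCCC#CC(=O)OCC[Si](C)(C)C
F9 | step 5 | 2-(trimethylsilyl)ethyl (2Z)-2-[(2R)-1-oxo-1-{[(2S)-2-(prop-1-en-2-yl)-2,3-dihydro-1-benzofuran-5-yl]methoxy}propan-2-yl]oct-2-enoate | C=C(C)[C@@H]1Cc2cc(COC(=O)[C@H](C)/C(=C/CCCCC)C(=O)OCC[Si](C)(C)C)ccc2O1
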